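**Retrosynthetic overview**
- Feature: in the seven-membered ring, the carbinol C10, the oxirane carbon C9 and the methyl-bearing oxirane carbon C8 are a masked 3-methylcyclohept-2-enone (C10=O, C8=C9). Removing C9 leaves a 2-methylcyclohexanone with C8 bonded to C10; its other α-carbon, C1, is quaternary, so it can enolise only toward C8.
- Final disconnections: oxirane and C10–OH ← enone 33 ← one-carbon ring expansion of the C8=C10 silyl enol ether 29 (cyclopropanation with CH2I2, then oxidative cleavage of the C8–C10 bond).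
- Hydrindanone 29 ← six-membered ring by ring-closing metathesis (C6=C7) on a cyclopentanone whose trans C1/C5 substituents come from a conjugate addition–aldol reaction. C6–O comes from α-epoxidation and β-elimination; C2–O and C4–O come from enone reduction, hydroxyl-directed epoxidation and hydride opening.
- Ring order: five-membered ring (from cyclopentenone 1, which also supplies the absolute configuration) → six-membered ring (step 7) → seven-membered ring (step 19) → oxirane (step 22).

Key step: step 19

Remark on numbering: C1 is the ring-fusion carbon with the angular methyl, C2 (O-acetyl), C3 (CH2), C4 (isopropyl carbinol) and C5 (ring-fusion CH) complete the five-membered ring, and C6 (O-anisoyl), C7, C8 (methyl), C9, C10 complete the large ring; β is the face of the C1 methyl, and all bicyclic compounds have the C1 β-methyl / C5 α-H trans fusion.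
Remark on epimers: aldehyde 9 is racemic, so the C8 and C10 centres of 12–22 are carried as epimer mixtures; both centres are erased later (C10 in step 14, C8 in step 16).

Step 1
Reactants: 1 (R)-4-(tert-butyldimethylsilyloxy)cyclopent-2-en-1-one; 2 isopropylmagnesium chloride
Product: 5 (S)-4-isopropylcyclopent-2-en-1-one, via chloromagnesium enolate 3 (not isolated), via β-silyloxy ketone 4 (not isolated)
Conditions: iPrMgCl, CuBr·SMe2 (10 mol %), THF, −78 °C; aq NH4Cl; then DBU, CH2Cl2, 0 °C, short contact
Reagents that add atoms: isopropylmagnesium chloride, CC(C)[Mg]Cl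
Why: CuBr·SMe2-catalysed conjugate addition of the Grignard reagent occurs anti to the silyloxy group and so sets the isopropyl-bearing centre (later C4, used only as a relay), and E1cB loss of silanol from the β-silyloxy ketone then moves the enone to the other side of the ring.

Step 2
Reactants: 5 (S)-4-isopropylcyclopent-2-en-1-one
Product: 6 (S)-2-iodo-4-isopropylcyclopent-2-en-1-one
Conditions: I2, pyridine, CH2Cl2, 0 °C → rt
Reagents that add atoms: iodine, [I][I]
Why: Amine-mediated α-iodination of an enone (conjugate addition of pyridine, iodination of the enolate, elimination), which does not touch the γ-stereocentre.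

Step 3
Reactants: 6 (S)-2-iodo-4-isopropylcyclopent-2-en-1-one
Product: 7 (S)-4-isopropyl-2-methylcyclopent-2-en-1-one
Conditions: MeZnCl, Pd(PPh3)4 (5 mol %), THF, rt
Reagents that add atoms: methylzinc chloride, C[Zn]Cl
Why: Negishi coupling of the α-iodoenone installs the future C1 methyl group under neutral conditions, so the base-sensitive γ-centre should keep its configuration.

Step 4
Reactants: 8 2-methylbut-3-en-1-ol (racemic)
Product: 9 2-methylbut-3-enal (racemic)
Conditions: Dess–Martin periodinane, NaHCO3, CH2Cl2, 0 °C; filtered cold and used at once as a solution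
Reagents that add atoms: none
Why: Buffered Dess–Martin oxidation of a primary alcohol should give the β,γ-unsaturated aldehyde without the base or heat that would draw the double bond into conjugation.

Step 5
Reactants: 7 (S)-4-isopropyl-2-methylcyclopent-2-en-1-one; 10 vinylmagnesium bromide; 9 2-methylbut-3-enal
Product: 12 (2S,3S,4S)-2-(1-hydroxy-2-methylbut-3-en-1-yl)-4-isopropyl-2-methyl-3-vinylcyclopentan-1-one (side-chain epimers), via bromomagnesium enolate 11 (not isolated)
Conditions: vinylMgBr, CuBr·SMe2 (20 mol %), THF, −78 → −40 °C; then 9, −78 °C; aq NH4Cl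
Reagents that add atoms: vinylmagnesium bromide, C=C[Mg]Br; 2-methylbut-3-enal (9), C=CC(C)C=O
Why: Tandem conjugate addition–aldol reaction: the vinyl group (C6 and C7) adds to C5 anti to the isopropyl group, and the tetrasubstituted enolate then attacks the aldehyde anti to the new vinyl group, which creates the quaternary C1 with the trans C1/C5 relationship of the later ring fusion.

Step 6
Reactants: 12 aldol adduct
Product: 13 tert-butyldimethylsilyl ether of 12 at the C10 hydroxyl
Conditions: TBSOTf, 2,6-lutidine, CH2Cl2, −78 → 0 °C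
Reagents that add atoms: tert-butyldimethylsilyl triflate, CC(C)(C)[Si](C)(C)OS(=O)(=O)C(F)(F)F
Why: Silylation of the hindered aldol hydroxyl with a silyl triflate blocks retro-aldol cleavage and keeps C10 at the alcohol oxidation level through the hydride steps that follow.

Step 7
Reactants: 13 silyl ether diene
Product: 14 trans-fused hydrindenone: C2 ketone, 4α-isopropyl, C6=C7 alkene, C8 methyl, C10 OTBS
Conditions: second-generation Grubbs catalyst RuCl2(=CHPh)(H2IMes)(PCy3) (5 mol %), CH2Cl2, 40 °C
Reagents that add atoms: none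
Why: Ring-closing metathesis of the two terminal alkenes closes the six-membered ring (C6=C7) on the trans-disposed C1 and C5 substituents with loss of ethene; no stereocentre is formed.

Step 8
Reactants: 14 trans-fused hydrindenone
Product: 16 bicyclic cyclopentenone (C2 ketone; C3=C4 bearing the isopropyl group on C4; C6=C7; C10 OTBS), via trimethylsilyl enol ether 15 (not isolated)
Conditions: TMSOTf, Et3N, CH2Cl2, 0 °C; then Pd(OAc)2, MeCN, rt
Reagents that add atoms: none
Why: Saegusa–Ito oxidation: the ketone can enolise only toward C3 because C1 is quaternary, and palladium diacetate converts the silyl enol ether into the C3=C4 enone by β-hydride elimination of the C4 hydrogen, which removes the relay stereocentre.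

Step 9
Reactants: 16 bicyclic cyclopentenone
Product: 17 allylic alcohol: 2β-hydroxy, C3=C4 (isopropyl on C4), C6=C7, C10 OTBS
Conditions: NaBH4, CeCl3·7H2O, MeOH, −78 → 0 °C
Reagents that add atoms: none
Why: Luche 1,2-reduction; hydride should attack C2 from the α-face, opposite the adjacent angular methyl group, and give the 2β-alcohol.

Step 10
Reactants: 17 allylic alcohol
Product: 18 epoxy alcohol: 2β-hydroxy-3β,4β-epoxide with 4α-isopropyl
Conditions: VO(acac)2 (5 mol %), tBuOOH, CH2Cl2, 0 °C → rt
Reagents that add atoms: tert-butyl hydroperoxide, CC(C)(C)OO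
Why: Hydroxyl-directed VO(acac)2-catalysed epoxidation delivers oxygen to the allylic C3=C4 bond on the face of the 2β-hydroxyl, which sets the C4–O bond β (and C3 likewise) and leaves the remote C6=C7 bond alone.

Step 11
Reactants: 18 epoxy alcohol
Product: 19 cis-1,3-diol: 2β-hydroxy, 4β-hydroxy-4α-isopropyl, C3 methylene
Conditions: LiEt3BH, THF, 0 °C → rt
Reagents that add atoms: none
Why: Reductive opening of a trisubstituted epoxide by SN2 attack of hydride at the less substituted C3 from the α-face keeps the C4–O bond, so the tertiary 4β-alcohol with the 4α-isopropyl group should result.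

Step 12
Reactants: 19 cis-1,3-diol
Product: 20 2β-acetate of 19 (tertiary 4β-hydroxyl free)
Conditions: Ac2O, pyridine, DMAP (cat.), CH2Cl2, rt
Reagents that add atoms: acetic anhydride, CC(=O)OC(C)=O
Why: DMAP-catalysed acetylation is selective for the secondary C2 hydroxyl over the tertiary C4 hydroxyl.

Step 13
Reactants: 20 acetate
Product: 21 C10 alcohol (2β-acetate, 4β-hydroxyl, C6=C7)
Conditions: HF·pyridine, pyridine, THF, 0 °C → rt
Reagents that add atoms: none
Why: Fluoride cleavage of the silyl ether under slightly acidic conditions should free the C10 hydroxyl without migration or loss of the acetate.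

Step 14
Reactants: 21 C10 alcohol
Product: 22 β,γ-unsaturated ketone: C10 ketone, C8 methyl (epimers), C6=C7, 4β-hydroxyl, 2β-acetate
Conditions: Dess–Martin periodinane, NaHCO3, CH2Cl2, 0 °C → rt
Reagents that add atoms: none
Why: Buffered Dess–Martin oxidation converts the hindered secondary alcohol into the C10 ketone, merges the C10 epimers, and should neither touch the tertiary alcohol nor move the C6=C7 bond into conjugation.

Step 15
Reactants: 22 β,γ-unsaturated ketone
Product: 23 triethylsilyl ether of 22 at the tertiary C4 hydroxyl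
Conditions: TESOTf, 2,6-lutidine, CH2Cl2, −78 °C
Reagents that add atoms: triethylsilyl triflate, CC[Si](CC)(CC)OS(=O)(=O)C(F)(F)F
Why: Silylation of a tertiary alcohol with a silyl triflate and a weak base at low temperature is faster than enol silylation of the hindered ketone, and it removes a hydroxyl that could steer the next epoxidation to the β-face.

Step 16
Reactants: 23 silyl ether ketone
Product: 25 γ-hydroxy enone (6α-hydroxy; C7=C8; C10 ketone; 4β-OTES; 2β-OAc), via α-epoxy ketone 24 (not isolated)
Conditions: mCPBA, NaHCO3, CH2Cl2, 0 °C; then DBU (0.2 equiv), CH2Cl2, 0 °C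
Reagents that add atoms: 3-chloroperbenzoic acid, OOC(=O)c1cccc(Cl)c1
Why: Peracid epoxidation of C6=C7 from the α-face, away from the axial angular methyl group and the 4β-silyloxy group, followed by E1cB opening of the β,γ-epoxy ketone through the C8 enolate, should give the conjugated enone with the C6–O bond α (trans to the angular methyl) and removes the C8 stereocentre.

Step 17
Reactants: 25 γ-hydroxy enone; 26 4-methoxybenzoyl chloride
Product: 27 6α-(4-methoxybenzoyloxy) enone
Conditions: Et3N, DMAP (cat.), CH2Cl2, 0 °C → rt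
Reagents that add atoms: 4-methoxybenzoyl chloride, COc1ccc(C(=O)Cl)cc1
Why: DMAP-catalysed acylation of the only free hydroxyl, the secondary allylic C6–OH, with retention at C6.

Step 18
Reactants: 27 6α-(4-methoxybenzoyloxy) enone
Product: 29 trimethylsilyl enol ether (C8=C10–OTMS; 6α-anisoate; 4β-OTES; 2β-OAc), via lithium enolate 28 (not isolated)
Conditions: LiBH(s-Bu)3, THF, −78 °C; then TMSCl, Et3N, −78 → 0 °C
Reagents that add atoms: chlorotrimethylsilane, C[Si](C)(C)Cl
Why: Conjugate reduction of an enone whose β-carbon C7 carries no extra substituent and whose carbonyl is shielded by the quaternary C1, followed by O-silylation of the enolate, gives the tetrasubstituted enol ether regiospecifically; the esters should not react with the bulky hydride at −78 °C.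

Step 19
Reactants: 29 trimethylsilyl enol ether; 30 diiodomethane
Product: 33 hydroazulenone (C10 ketone; C8=C9 bearing the methyl on C8; 6α-anisoate; 4β-OTES; 2β-OAc), via siloxycyclopropane 31 (not isolated), via β-chloro ketone 32 (not isolated)
Conditions: Et2Zn, CH2I2, CH2Cl2, 0 °C → rt; then FeCl3, DMF, 0 °C; then NaOAc, MeOH, 40 °C
Reagents that add atoms: diiodomethane, ICI
Why: Furukawa-modified Simmons–Smith cyclopropanation of the electron-rich enol ether by EtZnCH2I forms C8–C9 and C9–C10 in a concerted syn addition that closes the three-membered ring. FeCl3 then oxidises the siloxycyclopropane by one electron, the silyl group leaves as Me3SiCl, and the C10 oxy radical breaks the internal C8–C10 bond, so the bicyclo[4.1.0]heptane opens to the seven-membered ring by fragmentation (not by a new cyclisation) and the tertiary C8 radical takes up chlorine; NaOAc removes HCl through the C9 enolate to give the conjugated C8=C9 enone. The closest known reaction is the Ito–Saegusa ring expansion of 1-silyloxy-2-methylcyclohexenes to 3-methylcyclohept-2-enones. No new stereocentre survives, because C8 and C10 of the cyclopropane both become sp2, so the face of carbenoid attack does not matter. The step needs the enol ether at C8=C10 only, which the quaternary C1 guarantees, and internal instead of external cyclopropane cleavage, which the tertiary C8 radical favours; the trans ring fusion is safe because C1 is quaternary and C5–H is not α to a carbonyl.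

Step 20
Reactants: 33 hydroazulenone
Product: 34 10β-allylic alcohol
Conditions: NaBH4, CeCl3·7H2O, MeOH, −78 °C
Reagents that add atoms: none
Why: Luche 1,2-reduction; hydride should add to C10 from the α-face, opposite the adjacent angular methyl group, to give the 10β-alcohol.

Step 21
Reactants: 34 10β-allylic alcohol
Product: 35 10β-triethylsilyl ether
Conditions: TESOTf, 2,6-lutidine, CH2Cl2, −78 °C
Reagents that add atoms: triethylsilyl triflate, CC[Si](CC)(CC)OS(=O)(=O)C(F)(F)F
Why: Silylation turns a hydroxyl that would direct a peracid to its own face into a bulky group that blocks the β-face.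

Step 22
Reactants: 35 10β-triethylsilyl ether
Product: 36 8α,9α-epoxide
Conditions: mCPBA, NaHCO3, CH2Cl2, 0 °C
Reagents that add atoms: 3-chloroperbenzoic acid, OOC(=O)c1cccc(Cl)c1
Why: Peracid epoxidation of the trisubstituted C8=C9 bond anti to the allylic silyloxy group and the angular methyl group should place the oxirane on the α-face, which makes the C8 methyl β and sets C9.

Step 23
Reactants: 36 8α,9α-epoxide
Product: 37 CNP0371526.1
Conditions: HF·pyridine, pyridine, THF, 0 °C → rt
Reagents that add atoms: none
Why: Buffered fluoride cleavage should remove the secondary and the tertiary triethylsilyl ether without opening the epoxide or moving the esters.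

**Compound list**
1 | (R)-4-(tert-butyldimethylsilyloxy)cyclopent-2-en-1-one | O=C1C[C@@H](O[Si](C)(C)C(C)(C)C)C=C1 | starting material
2 | isopropylmagnesium chloride | CC(C)[Mg]Cl | starting material
3 | chloromagnesium enolate of 4 (enolate on the side of the isopropyl carbon) | Cl[Mg]OC1=C[C@@H](C(C)C)[C@H](O[Si](C)(C)C(C)(C)C)C1 | intermediate
4 | (3S,4R)-3-isopropyl-4-(tert-butyldimethylsilyloxy)cyclopentan-1-one | O=C1C[C@@H](C(C)C)[C@H](O[Si](C)(C)C(C)(C)C)C1 | intermediate
5 | (S)-4-isopropylcyclopent-2-en-1-one | O=C1C[C@@H](C(C)C)C=C1 | intermediate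
6 | (S)-2-iodo-4-isopropylcyclopent-2-en-1-one | O=C1C[C@@H](C(C)C)C=C1I | intermediate
7 | (S)-4-isopropyl-2-methylcyclopent-2-en-1-one | O=C1C[C@@H](C(C)C)C=C1C | intermediate
8 | 2-methylbut-3-en-1-ol (racemic) | C=CC(C)CO | starting material
9 | 2-methylbut-3-enal (racemic) | C=CC(C)C=O | intermediate
10 | vinylmagnesium bromide | C=C[Mg]Br | starting material
11 | bromomagnesium C1=C2 enolate of trans-4-isopropyl-2-methyl-3-vinylcyclopentanone (vinyl β on C5, isopropyl α on C4) | CC1=C(O[Mg]Br)C[C@@H](C(C)C)[C@@H]1C=C | intermediate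
12 | (2S,3S,4S)-2-(1-hydroxy-2-methylbut-3-en-1-yl)-4-isopropyl-2-methyl-3-vinylcyclopentan-1-one (epimers at side-chain C8 and C10) | C=CC(C)C(O)[C@]1(C)[C@@H](C=C)[C@H](C(C)C)CC1=O | intermediate
13 | tert-butyldimethylsilyl ether of 12 at C10–OH | C=CC(C)C(O[Si](C)(C)C(C)(C)C)[C@]1(C)[C@@H](C=C)[C@H](C(C)C)CC1=O | intermediate
14 | trans-fused hydrindenone: C2 ketone, 4α-isopropyl (4β-H), C6=C7, C8 methyl, C10 OTBS (C8/C10 epimers) | CC1C(O[Si](C)(C)C(C)(C)C)[C@]3(C)[C@@H](C=C1)[C@H](C(C)C)CC3=O | intermediate
15 | C2=C3 trimethylsilyl enol ether of 14 | CC1C(O[Si](C)(C)C(C)(C)C)[C@]3(C)[C@@H](C=C1)[C@H](C(C)C)C=C3O[Si](C)(C)C | intermediate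
16 | bicyclic cyclopentenone: C2 ketone, C3=C4 with isopropyl on C4, C6=C7, C10 OTBS | CC1C(O[Si](C)(C)C(C)(C)C)[C@]3(C)[C@@H](C=C1)C(C(C)C)=CC3=O | intermediate
17 | 2β-allylic alcohol from 16 | CC1C(O[Si](C)(C)C(C)(C)C)[C@]3(C)[C@@H](C=C1)C(C(C)C)=C[C@H]3O | intermediate
18 | 2β-hydroxy-3β,4β-epoxide with 4α-isopropyl, C6=C7, C10 OTBS | CC1C(O[Si](C)(C)C(C)(C)C)[C@]3(C)[C@@H](C=C1)[C@@]5(C(C)C)O[C@H]5[C@H]3O | intermediate
19 | 2β,4β-diol with 4α-isopropyl, C6=C7, C10 OTBS | CC1C(O[Si](C)(C)C(C)(C)C)[C@]3(C)[C@@H](C=C1)[C@](O)(C(C)C)C[C@H]3O | intermediate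
20 | 2β-acetate of 19 | CC1C(O[Si](C)(C)C(C)(C)C)[C@]3(C)[C@@H](C=C1)[C@](O)(C(C)C)C[C@H]3OC(C)=O | intermediate
21 | 2β-acetoxy-4β,10-diol, C6=C7 (C8/C10 epimers) | CC1C(O)[C@]3(C)[C@@H](C=C1)[C@](O)(C(C)C)C[C@H]3OC(C)=O | intermediate
22 | 2β-acetoxy-4β-hydroxy C10 ketone with C6=C7 (C8 epimers) | CC1C(=O)[C@]3(C)[C@@H](C=C1)[C@](O)(C(C)C)C[C@H]3OC(C)=O | intermediate
23 | 4β-triethylsilyl ether of 22 | CC1C(=O)[C@]3(C)[C@@H](C=C1)[C@](O[Si](CC)(CC)CC)(C(C)C)C[C@H]3OC(C)=O | intermediate
24 | 6α,7α-epoxy C10 ketone | CC1C(=O)[C@]3(C)[C@@H]([C@H]4O[C@@H]14)[C@](O[Si](CC)(CC)CC)(C(C)C)C[C@H]3OC(C)=O | intermediate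
25 | 6α-hydroxy C7=C8 enone (C10 ketone), 4β-OTES, 2β-OAc | CC=1C(=O)[C@]3(C)[C@@H]([C@@H](O)C=1)[C@](O[Si](CC)(CC)CC)(C(C)C)C[C@H]3OC(C)=O | intermediate
26 | 4-methoxybenzoyl chloride | COc1ccc(C(=O)Cl)cc1 | starting material
27 | 6α-(4-methoxybenzoyloxy) C7=C8 enone | CC=1C(=O)[C@]3(C)[C@@H]([C@@H](OC(=O)c2ccc(OC)cc2)C=1)[C@](O[Si](CC)(CC)CC)(C(C)C)C[C@H]3OC(C)=O | intermediate
28 | lithium C8=C10 enolate from conjugate reduction of 27 | CC1=C(O[Li])[C@]3(C)[C@@H]([C@@H](OC(=O)c2ccc(OC)cc2)C1)[C@](O[Si](CC)(CC)CC)(C(C)C)C[C@H]3OC(C)=O | intermediate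
29 | trans-hydrindanone trimethylsilyl enol ether (C8=C10–OTMS, 6α-anisoate, 4β-OTES, 2β-OAc) | CC1=C(O[Si](C)(C)C)[C@]3(C)[C@@H]([C@@H](OC(=O)c2ccc(OC)cc2)C1)[C@](O[Si](CC)(CC)CC)(C(C)C)C[C@H]3OC(C)=O | intermediate
30 | diiodomethane | ICI | starting material
31 | siloxycyclopropane (C8–C9–C10 ring, OTMS on C10; cyclopropane face not defined) | CC12CC1(O[Si](C)(C)C)[C@]3(C)[C@@H]([C@@H](OC(=O)c4ccc(OC)cc4)C2)[C@](O[Si](CC)(CC)CC)(C(C)C)C[C@H]3OC(C)=O | intermediate
32 | β-chloro ketone: seven-membered ring, C10 ketone, C9 methylene, C8 chloro and methyl (C8 not defined) | CC1(Cl)CC(=O)[C@]3(C)[C@@H]([C@@H](OC(=O)c2ccc(OC)cc2)C1)[C@](O[Si](CC)(CC)CC)(C(C)C)C[C@H]3OC(C)=O | intermediate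
33 | hydroazulenone: C10 ketone, C8=C9 with methyl on C8, 6α-anisoate, 4β-OTES, 2β-OAc | COc1ccc(C(=O)O[C@H]2CC(C)=CC(=O)[C@]3(C)[C@@H]2[C@](O[Si](CC)(CC)CC)(C(C)C)C[C@H]3OC(C)=O)cc1 | intermediate
34 | 10β-allylic alcohol from 33 | COc1ccc(C(=O)O[C@H]2CC(C)=C[C@H](O)[C@]3(C)[C@@H]2[C@](O[Si](CC)(CC)CC)(C(C)C)C[C@H]3OC(C)=O)cc1 | intermediate
35 | 10β-triethylsilyl ether of 34 | COc1ccc(C(=O)O[C@H]2CC(C)=C[C@H](O[Si](CC)(CC)CC)[C@]3(C)[C@@H]2[C@](O[Si](CC)(CC)CC)(C(C)C)C[C@H]3OC(C)=O)cc1 | intermediate
36 | 8α,9α-epoxide, 4β,10β-bis(triethylsilyl) ether | COc1ccc(C(=O)O[C@H]2C[C@@]3(C)O[C@H]3[C@H](O[Si](CC)(CC)CC)[C@]3(C)[C@@H]2[C@](O[Si](CC)(CC)CC)(C(C)C)C[C@H]3OC(C)=O)cc1 | intermediate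
37 | CNP0371526.1 | COc1ccc(C(=O)O[C@H]2C[C@@]3(C)O[C@H]3[C@H](O)[C@]3(C)[C@@H]2[C@](O)(C(C)C)C[C@H]3OC(C)=O)cc1 | target

**Step count and risks**
Total step count: 23. Longest linear sequence: 22 steps (steps 1–3 and 5–23, from 1 to 37); step 4 is a one-step side branch.

The three steps most likely to fail:

- **Step 19.** Transfer of the methylene from EtZnCH2I to the crowded tetrasubstituted enol ether next to the quaternary C1 may be slow, so that the enol ether hydrolyses back to the ketone on work-up; the esters may also suffer during the basic loss of HCl. Fallback: starting again from 29, dibromocarbene (CHBr3, KOtBu, pentane, −30 °C), a smaller and more electrophilic carbene, would give the dibromocyclopropane F3. On warming, F3 should ionise a bromide, open the same C8–C10 bond and lose Me3SiBr to give the 9-bromo enone F4. Bu3SnH with Pd(PPh3)4 would then replace the vinylic bromine by hydrogen, and the route is rejoined at 33.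
- **Step 5.** Proton transfer from the enolisable aldehyde to the hindered enolate, or drift of the aldehyde double bond into conjugation, may leave only the simple 1,4-adduct. Fallback: from 7, the conjugate addition is run with TMSCl present to give the isolable trimethylsilyl enol ether F1. A TiCl4-mediated Mukaiyama aldol addition of F1 to 9 at −78 °C, which involves no basic enolate, then returns to 12.
- **Step 16.** Delivery of the peracid to the β-face of C6=C7 (poor facial selectivity) would put the C6 oxygen cis to the angular methyl. Fallback: from 23, the β-epoxide gives on the same base treatment the 6β-alcohol F2, the C6 epimer of 25. A Mitsunobu reaction of F2 with 4-methoxybenzoic acid (PPh3, diisopropyl azodicarboxylate) inverts C6 and installs the ester in one operation, so the route is rejoined at 27; any 25 formed alongside is acylated as in step 17.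

Further compounds
F1 | step 5 | trimethylsilyl enol ether (C1=C2) of trans-4-isopropyl-2-methyl-3-vinylcyclopentanone | CC1=C(O[Si](C)(C)C)C[C@@H](C(C)C)[C@@H]1C=C
F2 | step 16 | 6β-hydroxy C7=C8 enone (C6 epimer of 25) | CC=1C(=O)[C@]3(C)[C@@H]([C@H](O)C=1)[C@](O[Si](CC)(CC)CC)(C(C)C)C[C@H]3OC(C)=O
F3 | step 19 | 9,9-dibromo siloxycyclopropane from 29 | CC12C(Br)(Br)C1(O[Si](C)(C)C)[C@]3(C)[C@@H]([C@@H](OC(=O)c4ccc(OC)cc4)C2)[C@](O[Si](CC)(CC)CC)(C(C)C)C[C@H]3OC(C)=O
F4 | step 19 | 9-bromo hydroazulenone (9-bromo derivative of 33) | CC1=C(Br)C(=O)[C@]3(C)[C@@H]([C@@H](OC(=O)c2ccc(OC)cc2)C1)[C@](O[Si](CC)(CC)CC)(C(C)C)C[C@H]3OC(C)=O
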